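Testudinariol A is C2-symmetric, and in each cyclopentane (C1 carbinol, C2 isopropenyl-bearing, C5 oxane-bearing) the C3–C4 bond joins the only two unfunctionalised ring atoms. Both C3–C4 bonds are therefore formed last among the ring bonds, in one two-fold ring-closing metathesis of an open-chain, C2-symmetric bis-triene that already carries all eight stereocentres and both (Z)-alkylidene oxanes; C2 and C5 each bear the vinyl group that becomes C3 or C4. Hydrogenation then gives the CH2–CH2 bridges. The precursor arises from two successive Wittig olefinations of an oxan-3-one with a C4 bis-phosphonium linker and a double Evans dienolate aldol; the isopropenyl groups are unveiled at the end.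

Key step: step 11

Remark: atom labels follow the overview (cyclopentane C1–C5); on each oxane, C2′ is the carbon bonded to C5, C5′ the alkylidene carbon and C6′ the OCH2 carbon. Imide 19 is made in step 9 and not assumed to be bought. In two-fold steps the singly converted species is numbered as an unisolated intermediate.

**Route**

Step 1
Reactants: 1 methyl pent-4-enoate; 2 (Z)-but-2-ene-1,4-diol
Product: 3 methyl (4E)-6-hydroxyhex-4-enoate
Conditions: second-generation Grubbs catalyst RuCl2(=CHPh)(H2IMes)(PCy3) (2 mol%), 2 (3 equiv), CH2Cl2, 40 °C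
Reagents that add atoms: none
Why: Olefin cross-metathesis of a terminal alkene with an excess of the symmetric allylic diol should give the thermodynamically favoured (E)-allylic alcohol, the ester being inert to the catalyst.

Step 2
Reactants: 3 methyl (4E)-6-hydroxyhex-4-enoate
Product: 4 methyl 3-[(2R,3R)-3-(hydroxymethyl)oxiran-2-yl]propanoate
Conditions: Ti(OiPr)4 (10 mol%), D-(−)-diethyl tartrate (12 mol%), t-BuOOH, 4 Å molecular sieves, CH2Cl2, −20 °C
Reagents that add atoms: tert-butyl hydroperoxide, CC(C)(C)OO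
Why: Sharpless asymmetric epoxidation of an (E)-allylic alcohol, in which the catalyst formed from Ti(OiPr)4 and D-(−)-diethyl tartrate delivers oxygen to the alkene face that gives the (2R,3R)-epoxide and so fixes C2′ and, through the inversion of step 3, C5.

Step 3
Reactants: 4 methyl 3-[(2R,3R)-3-(hydroxymethyl)oxiran-2-yl]propanoate
Product: 6 (5R)-5-[(2S)-1-hydroxybut-3-en-2-yl]oxolan-2-one, via dihydroxy ester 5 (not isolated)
Conditions: CH2=CHMgBr (4 equiv), CuI (2 equiv), THF, −40 to −20 °C; aq NH4Cl; then TsOH·H2O (5 mol%), CH2Cl2, rt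
Reagents that add atoms: vinylmagnesium bromide, C=C[Mg]Br
Why: Alkoxide-directed SN2 opening of the 2,3-epoxy alcohol by the cuprate formed from CH2=CHMgBr and CuI at the carbon next to the carbinol inverts that centre (C5, vinyl anti to the C2′–O bond) without touching the ester, and the freed 4-hydroxy ester closes to the γ-lactone under acid catalysis.

Step 4
Reactants: 6 (5R)-5-[(2S)-1-hydroxybut-3-en-2-yl]oxolan-2-one
Product: 7 (5R,6S)-1-[dimethyl(oxo)-λ6-sulfanylidene]-5-hydroxy-6-(hydroxymethyl)oct-7-en-2-one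
Conditions: Me3S(O)I (3 equiv), KOtBu (3 equiv), THF, reflux; then 6, 0 °C to rt
Reagents that add atoms: trimethylsulfoxonium iodide, C[S+](C)(C)=O.[I-]
Why: Acyl substitution of the lactone by dimethylsulfoxonium methylide should give the stabilised β-keto sulfoxonium ylide and free the C2′ hydroxyl, with no stereocentre involved.

Step 5
Reactants: 7 (5R,6S)-1-[dimethyl(oxo)-λ6-sulfanylidene]-5-hydroxy-6-(hydroxymethyl)oct-7-en-2-one
Product: 8 (6R)-6-[(2S)-1-hydroxybut-3-en-2-yl]oxan-3-one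
Conditions: [Ir(cod)Cl]2 (2 mol%), 1,2-dichloroethane (0.01 M), 70 °C
Reagents that add atoms: none
Why: Carbene transfer from the sulfoxonium ylide catalysed by [Ir(cod)Cl]2 (loss of DMSO) with intramolecular O–H insertion by the secondary hydroxyl closes the six-membered oxan-3-one, the primary hydroxyl being able to form only an eight-membered ring.

Step 6
Reactants: 8 (6R)-6-[(2S)-1-hydroxybut-3-en-2-yl]oxan-3-one; 9 butane-1,4-diylbis(triphenylphosphonium) dibromide
Product: 11 [4-{(3Z,6R)-6-[(2S)-1-hydroxybut-3-en-2-yl]oxan-3-ylidene}butyl]triphenylphosphonium bromide, via mono-ylide 10 (not isolated)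
Conditions: 9 (3 equiv), KN(SiMe3)2 (2 equiv), THF, −78 to 0 °C; then 8 (1 equiv), −78 °C to rt; aq NH4Br; silica gel, CH2Cl2–MeOH
Reagents that add atoms: none
Why: Wittig olefination of the α-alkoxy ketone by the lithium-free mono-ylide of 9, a reaction type known to place the new chain cis to the oxygen-bearing methylene and so to give the (Z)-alkylidene at C5′, the excess of 9 keeping the second phosphonium terminus intact and the ylide being too weak a base to be quenched by the primary alcohol.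

Step 7
Reactants: 11 [4-{(3Z,6R)-6-[(2S)-1-hydroxybut-3-en-2-yl]oxan-3-ylidene}butyl]triphenylphosphonium bromide; 8 (6R)-6-[(2S)-1-hydroxybut-3-en-2-yl]oxan-3-one
Product: 13 1,4-bis{(3Z,6R)-6-[(2S)-1-hydroxybut-3-en-2-yl]oxan-3-ylidene}butane, via mono-olefin ylide 12 (not isolated)
Conditions: 11, KN(SiMe3)2 (1.0 equiv), THF, −78 to 0 °C; then 8 (1.2 equiv), −78 °C to rt
Reagents that add atoms: none
Why: Second Wittig olefination of the same α-alkoxy ketone by the unstabilised ylide made at the remaining phosphonium terminus (the P–CH2 group being far more acidic than the hydroxyls), which should again place the chain cis to the OCH2 group and complete the C2-symmetric (Z,Z)-diene.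

Step 8
Reactants: 13 1,4-bis{(3Z,6R)-6-[(2S)-1-hydroxybut-3-en-2-yl]oxan-3-ylidene}butane
Product: 15 1,4-bis{(3Z,6R)-6-[(2R)-1-oxobut-3-en-2-yl]oxan-3-ylidene}butane, via hydroxy aldehyde 14 (not isolated)
Conditions: Dess–Martin periodinane (2.6 equiv), CH2Cl2, 0 °C to rt; used crude at once
Reagents that add atoms: none
Why: Dess–Martin oxidation takes both primary alcohols to aldehydes without base, which should keep the α-vinyl stereocentre C5 from epimerising and the vinyl group out of conjugation.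

Step 9
Reactants: 16 (4S)-4-benzyl-1,3-oxazolidin-2-one; 17 (2E)-but-2-enoyl chloride
Product: 19 (4S)-4-benzyl-3-[(2E)-but-2-enoyl]-1,3-oxazolidin-2-one, via lithium oxazolidinide 18 (not isolated)
Conditions: n-BuLi, THF, −78 °C; then 17, −78 to 0 °C
Reagents that add atoms: none
Why: N-Acylation of the lithiated oxazolidinone with the acid chloride is a standard acyl substitution that leaves the auxiliary stereocentre untouched.

Step 10
Reactants: 15 1,4-bis{(3Z,6R)-6-[(2R)-1-oxobut-3-en-2-yl]oxan-3-ylidene}butane; 19 (4S)-4-benzyl-3-[(2E)-but-2-enoyl]-1,3-oxazolidin-2-one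
Product: 22 1,4-bis{(3Z,6R)-6-[(3S,4R,5S)-5-{[(4S)-4-benzyl-2-oxo-1,3-oxazolidin-3-yl]carbonyl}-4-hydroxyhepta-1,6-dien-3-yl]oxan-3-ylidene}butane, via boron dienolate 20 (not isolated), via mono-aldol aldehyde 21 (not isolated)
Conditions: 19 (2.6 equiv), Bu2BOTf, iPr2NEt, CH2Cl2, −78 to 0 °C; then 15, −78 to −20 °C; pH 7 buffer, MeOH, 30% H2O2, 0 °C
Reagents that add atoms: none
Why: Evans syn-aldol reaction in which the (Z)-dibutylboron dienolate adds through its α-carbon in a closed chair transition state, the (S)-benzyl auxiliary fixing C2 and C1 of each half (vinyl and hydroxyl syn), a reagent control that coincides with the anti preference of (Z)-enolates relative to the α-stereocentre C5.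

Step 11
Reactants: 22 1,4-bis{(3Z,6R)-6-[(3S,4R,5S)-5-{[(4S)-4-benzyl-2-oxo-1,3-oxazolidin-3-yl]carbonyl}-4-hydroxyhepta-1,6-dien-3-yl]oxan-3-ylidene}butane
Product: 24 1,4-bis{(3Z,6R)-6-[(1S,4S,5R)-4-{[(4S)-4-benzyl-2-oxo-1,3-oxazolidin-3-yl]carbonyl}-5-hydroxycyclopent-2-en-1-yl]oxan-3-ylidene}butane, via mono-cyclopentene 23 (not isolated)
Conditions: second-generation Grubbs catalyst RuCl2(=CHPh)(H2IMes)(PCy3) (10 mol%), CH2Cl2 (0.002 M), 40 °C
Reagents that add atoms: none
Why: Each half of 22 is a 3,5-disubstituted hepta-1,6-dien-4-ol, so the alkylidene complex formed from RuCl2(=CHPh)(H2IMes)(PCy3) at one terminal vinyl group adds [2+2] to the other vinyl group of the same half and cycloreversion of the metallacyclobutane joins C3 to C4 as a cis-alkene with loss of ethene; the closest known reaction type is ring-closing metathesis of 1,6-dienes to cyclopent-3-enols, run here twice in one flask. Both rings close in the same mode, a five-membered carbocycle formed from the two vinyl termini of a 1,6-diene, and neither the oxanes nor the oxazolidinones take part. No stereocentre is created: C1, C2 and C5 of each ring come unchanged from steps 3 and 10, and the ring closure only turns the open-chain relations into hydroxyl cis to the C2 substituent and trans to the C5 substituent. The step needs chemoselectivity for the four monosubstituted vinyl groups over the two trisubstituted exocyclic alkenes, which is secured by the low reactivity of trisubstituted alkenes and by the fact that their engagement could only give bridgehead alkenes or medium rings. It also needs pairing of vinyl groups within one half and not across the molecule, which the 1,6-relation, the branching at C2 and C5 and high dilution secure, the alternative being a ring of more than twenty atoms. The neutral conditions should leave the acidic C2–H next to the imide carbonyl and the free hydroxyls untouched.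

Step 12
Reactants: 24 1,4-bis{(3Z,6R)-6-[(1S,4S,5R)-4-{[(4S)-4-benzyl-2-oxo-1,3-oxazolidin-3-yl]carbonyl}-5-hydroxycyclopent-2-en-1-yl]oxan-3-ylidene}butane
Product: 26 1,4-bis{(3Z,6R)-6-[(1S,2R,3S)-3-{[(4S)-4-benzyl-2-oxo-1,3-oxazolidin-3-yl]carbonyl}-2-hydroxycyclopentyl]oxan-3-ylidene}butane, via half-reduced imide 25 (not isolated)
Conditions: H2 (1 atm), RhCl(PPh3)3 (10 mol%), benzene–EtOH, rt
Reagents that add atoms: none
Why: Homogeneous hydrogenation with RhCl(PPh3)3 should saturate the two cis-disubstituted cyclopentene bonds and leave the trisubstituted exocyclic alkenes, without creating a stereocentre or moving the ring alkene into conjugation with the imide.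

Step 13
Reactants: 26 1,4-bis{(3Z,6R)-6-[(1S,2R,3S)-3-{[(4S)-4-benzyl-2-oxo-1,3-oxazolidin-3-yl]carbonyl}-2-hydroxycyclopentyl]oxan-3-ylidene}butane
Product: 28 1,4-bis{(3Z,6R)-6-[(1S,2R,3S)-2-hydroxy-3-[methoxy(methyl)carbamoyl]cyclopentyl]oxan-3-ylidene}butane, via mono-Weinreb amide 27 (not isolated)
Conditions: MeNH(OMe)·HCl (6 equiv), AlMe3 (6 equiv), CH2Cl2, −15 to 0 °C; aq potassium sodium tartrate
Reagents that add atoms: N,O-dimethylhydroxylamine hydrochloride, CNOC.Cl
Why: Transamidation of the β-hydroxy imides by the amide formed from AlMe3 and MeNH(OMe)·HCl, assisted by the neighbouring hydroxyl, should give the Weinreb amides and release the auxiliary without epimerising C2.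

Step 14
Reactants: 28 1,4-bis{(3Z,6R)-6-[(1S,2R,3S)-2-hydroxy-3-[methoxy(methyl)carbamoyl]cyclopentyl]oxan-3-ylidene}butane
Product: 30 1,4-bis{(3Z,6R)-6-[(1S,2R,3S)-3-acetyl-2-hydroxycyclopentyl]oxan-3-ylidene}butane, via mono-methyl ketone 29 (not isolated)
Conditions: MeMgBr (8 equiv), THF, −20 to 0 °C; aq NH4Cl
Reagents that add atoms: methylmagnesium bromide, C[Mg]Br
Why: Weinreb ketone synthesis, in which the chelated tetrahedral intermediate formed with MeMgBr survives until work-up so that each amide takes up one methyl group, the excess reagent only deprotonating the hydroxyls.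

Step 15
Reactants: 30 1,4-bis{(3Z,6R)-6-[(1S,2R,3S)-3-acetyl-2-hydroxycyclopentyl]oxan-3-ylidene}butane
Product: 32 testudinariol A, via mono-isopropenyl ketone 31 (not isolated)
Conditions: CH2Br2, Zn, TiCl4 (premixed in THF), CH2Cl2, 0 °C to rt
Reagents that add atoms: dibromomethane, BrCBr
Why: Takai–Lombardo methylenation with the non-basic reagent formed from CH2Br2, Zn and TiCl4 converts the epimerisable β-hydroxy methyl ketones into the isopropenyl groups, so the cis relation of hydroxyl and C2 substituent set in step 10 should be kept.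

**Compound list**

1 | methyl pent-4-enoate | C=CCCC(=O)OC | starting material
2 | (Z)-but-2-ene-1,4-diol | OC/C=C\CO | starting material
3 | methyl (4E)-6-hydroxyhex-4-enoate | COC(=O)CC/C=C/CO | intermediate
4 | methyl 3-[(2R,3R)-3-(hydroxymethyl)oxiran-2-yl]propanoate | OC[C@H]1O[C@@H]1CCC(=O)OC | intermediate
5 | methyl (4R,5S)-4-hydroxy-5-(hydroxymethyl)hept-6-enoate | OC[C@H](C=C)[C@H](O)CCC(=O)OC | intermediate (not isolated)
6 | (5R)-5-[(2S)-1-hydroxybut-3-en-2-yl]oxolan-2-one | OC[C@H](C=C)[C@H]1CCC(=O)O1 | intermediate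
7 | (5R,6S)-1-[dimethyl(oxo)-λ6-sulfanylidene]-5-hydroxy-6-(hydroxymethyl)oct-7-en-2-one | OC[C@H](C=C)[C@H](O)CCC(=O)C=S(C)(C)=O | intermediate
8 | (6R)-6-[(2S)-1-hydroxybut-3-en-2-yl]oxan-3-one | OC[C@H](C=C)[C@H]1CCC(=O)CO1 | intermediate
9 | butane-1,4-diylbis(triphenylphosphonium) dibromide | [Br-].[Br-].c1ccccc1[P+](c1ccccc1)(c1ccccc1)CCCC[P+](c1ccccc1)(c1ccccc1)c1ccccc1 | starting material
10 | triphenyl[4-(triphenyl-λ5-phosphanylidene)butyl]phosphonium bromide (mono-ylide) | [Br-].c1ccccc1P(c1ccccc1)(c1ccccc1)=CCCC[P+](c1ccccc1)(c1ccccc1)c1ccccc1 | intermediate (not isolated)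
11 | [4-{(3Z,6R)-6-[(2S)-1-hydroxybut-3-en-2-yl]oxan-3-ylidene}butyl]triphenylphosphonium bromide | [Br-].OC[C@H](C=C)[C@H]1CC/C(=C/CCC[P+](c2ccccc2)(c2ccccc2)c2ccccc2)CO1 | intermediate
12 | (2S)-2-{(2R,5Z)-5-[4-(triphenyl-λ5-phosphanylidene)butylidene]oxan-2-yl}but-3-en-1-ol (mono-olefin ylide) | OC[C@H](C=C)[C@H]1CC/C(=C/CCC=P(c2ccccc2)(c2ccccc2)c2ccccc2)CO1 | intermediate (not isolated)
13 | 1,4-bis{(3Z,6R)-6-[(2S)-1-hydroxybut-3-en-2-yl]oxan-3-ylidene}butane | OC[C@H](C=C)[C@H]1CC/C(=C/CC/C=C2/CC[C@H]([C@@H](C=C)CO)OC2)CO1 | intermediate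
14 | hydroxy aldehyde (13 in which one CH2OH is oxidised to CHO) | O=C[C@H](C=C)[C@H]1CC/C(=C/CC/C=C2/CC[C@H]([C@@H](C=C)CO)OC2)CO1 | intermediate (not isolated)
15 | 1,4-bis{(3Z,6R)-6-[(2R)-1-oxobut-3-en-2-yl]oxan-3-ylidene}butane | O=C[C@H](C=C)[C@H]1CC/C(=C/CC/C=C2/CC[C@H]([C@@H](C=C)C=O)OC2)CO1 | intermediate
16 | (4S)-4-benzyl-1,3-oxazolidin-2-one | O=C1N[C@@H](Cc2ccccc2)CO1 | starting material
17 | (2E)-but-2-enoyl chloride | C/C=C/C(Cl)=O | starting material
18 | lithium (4S)-4-benzyl-2-oxo-1,3-oxazolidin-3-ide | [Li]N1[C@@H](Cc2ccccc2)COC1=O | intermediate (not isolated)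
19 | (4S)-4-benzyl-3-[(2E)-but-2-enoyl]-1,3-oxazolidin-2-one | C/C=C/C(=O)N1[C@@H](Cc2ccccc2)COC1=O | intermediate
20 | (4S)-4-benzyl-3-{(1Z)-1-[(dibutylboranyl)oxy]buta-1,3-dien-1-yl}-1,3-oxazolidin-2-one (boron dienolate) | CCCCB(CCCC)O/C(=C\C=C)N1[C@@H](Cc2ccccc2)COC1=O | intermediate (not isolated)
21 | mono-aldol aldehyde (one end as in 22, other end as in 15) | C=C[C@H](C(=O)N1[C@@H](Cc2ccccc2)COC1=O)[C@H](O)[C@H](C=C)[C@H]1CC/C(=C/CC/C=C2/CC[C@H]([C@@H](C=C)C=O)OC2)CO1 | intermediate (not isolated)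
22 | 1,4-bis{(3Z,6R)-6-[(3S,4R,5S)-5-{[(4S)-4-benzyl-2-oxo-1,3-oxazolidin-3-yl]carbonyl}-4-hydroxyhepta-1,6-dien-3-yl]oxan-3-ylidene}butane | C=C[C@H](C(=O)N1[C@@H](Cc2ccccc2)COC1=O)[C@H](O)[C@H](C=C)[C@H]1CC/C(=C/CC/C=C2/CC[C@H]([C@@H](C=C)[C@@H](O)[C@H](C=C)C(=O)N3[C@@H](Cc4ccccc4)COC3=O)OC2)CO1 | intermediate
23 | mono-cyclopentene (one end as in 24, other end as in 22) | O=C(N1[C@@H](Cc2ccccc2)COC1=O)[C@H]1C=C[C@H]([C@H]2CC/C(=C/CC/C=C3/CC[C@H]([C@@H](C=C)[C@@H](O)[C@H](C=C)C(=O)N4[C@@H](Cc5ccccc5)COC4=O)OC3)CO2)[C@H]1O | intermediate (not isolated)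
24 | 1,4-bis{(3Z,6R)-6-[(1S,4S,5R)-4-{[(4S)-4-benzyl-2-oxo-1,3-oxazolidin-3-yl]carbonyl}-5-hydroxycyclopent-2-en-1-yl]oxan-3-ylidene}butane | O=C(N1[C@@H](Cc2ccccc2)COC1=O)[C@H]1C=C[C@H]([C@H]2CC/C(=C/CC/C=C3/CC[C@H]([C@H]4C=C[C@H](C(=O)N5[C@@H](Cc6ccccc6)COC5=O)[C@@H]4O)OC3)CO2)[C@H]1O | intermediate
25 | half-reduced imide (one cyclopentane, one cyclopentene) | O=C(N1[C@@H](Cc2ccccc2)COC1=O)[C@H]1CC[C@H]([C@H]2CC/C(=C/CC/C=C3/CC[C@H]([C@H]4C=C[C@H](C(=O)N5[C@@H](Cc6ccccc6)COC5=O)[C@@H]4O)OC3)CO2)[C@H]1O | intermediate (not isolated)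
26 | 1,4-bis{(3Z,6R)-6-[(1S,2R,3S)-3-{[(4S)-4-benzyl-2-oxo-1,3-oxazolidin-3-yl]carbonyl}-2-hydroxycyclopentyl]oxan-3-ylidene}butane | O=C(N1[C@@H](Cc2ccccc2)COC1=O)[C@H]1CC[C@H]([C@H]2CC/C(=C/CC/C=C3/CC[C@H]([C@H]4CC[C@H](C(=O)N5[C@@H](Cc6ccccc6)COC5=O)[C@@H]4O)OC3)CO2)[C@H]1O | intermediate
27 | mono-Weinreb amide (one end as in 28, other end as in 26) | CON(C)C(=O)[C@H]1CC[C@H]([C@H]2CC/C(=C/CC/C=C3/CC[C@H]([C@H]4CC[C@H](C(=O)N5[C@@H](Cc6ccccc6)COC5=O)[C@@H]4O)OC3)CO2)[C@H]1O | intermediate (not isolated)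
28 | 1,4-bis{(3Z,6R)-6-[(1S,2R,3S)-2-hydroxy-3-[methoxy(methyl)carbamoyl]cyclopentyl]oxan-3-ylidene}butane | CON(C)C(=O)[C@H]1CC[C@H]([C@H]2CC/C(=C/CC/C=C3/CC[C@H]([C@H]4CC[C@H](C(=O)N(C)OC)[C@@H]4O)OC3)CO2)[C@H]1O | intermediate
29 | mono-methyl ketone (one end as in 30, other end as in 28) | CC(=O)[C@H]1CC[C@H]([C@H]2CC/C(=C/CC/C=C3/CC[C@H]([C@H]4CC[C@H](C(=O)N(C)OC)[C@@H]4O)OC3)CO2)[C@H]1O | intermediate (not isolated)
30 | 1,4-bis{(3Z,6R)-6-[(1S,2R,3S)-3-acetyl-2-hydroxycyclopentyl]oxan-3-ylidene}butane | CC(=O)[C@H]1CC[C@H]([C@H]2CC/C(=C/CC/C=C3/CC[C@H]([C@H]4CC[C@H](C(C)=O)[C@@H]4O)OC3)CO2)[C@H]1O | intermediate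
31 | mono-isopropenyl ketone (one end as in 32, other end as in 30) | C=C(C)[C@H]1CC[C@H]([C@H]2CC/C(=C/CC/C=C3/CC[C@H]([C@H]4CC[C@H](C(C)=O)[C@@H]4O)OC3)CO2)[C@H]1O | intermediate (not isolated)
32 | testudinariol A | C=C(C)[C@H]1CC[C@H]([C@H]2CC/C(=C/CC/C=C3/CC[C@H]([C@H]4CC[C@H](C(=C)C)[C@@H]4O)OC3)CO2)[C@H]1O | target

**Step count and risks**

Total step count: 15. Longest linear sequence: 14 steps (steps 1 to 8 and 10 to 15; step 9 is a one-step branch).

Steps most likely to fail:

1. Step 6. The (Z)-preference of α-alkoxy ketones in Wittig olefination is documented for open-chain ketones and may fade in the six-membered ring. Poor geometric selectivity, enolisation of the ketone by the ylide, or olefination at both ends of the linker in one pass could erode the supply of the mono-phosphonium salt. Fallback (sets out from 6, comes back at 13): the olefination is moved to an open-chain α-alkoxy ketone and the oxanes are closed afterwards. Lactone 6 is opened with [(4-methoxybenzyl)oxy]methyllithium (from the tributylstannane and n-BuLi, THF, −78 °C) to the open-chain α-alkoxy ketone diol F1. Both hydroxyls are silylated (Et3SiOTf, 2,6-lutidine) to the bis-silyl ether F2. Salt 9 is converted with KN(SiMe3)2 (2 equiv) into the bis-ylide F3, and its two-fold Wittig reaction with two molecules of F2 should give the (Z,Z)-diene F4. DDQ removes the two 4-methoxybenzyl ethers to the bis-allylic alcohol F5, and MsCl, LiCl and collidine convert it into the bis-allylic chloride F6. Bu4NF removes the four silyl groups to the tetraol dichloride F7, and NaH then closes both oxanes by 6-exo-tet attack of the C2′ alkoxides on the allylic chlorides, giving 13.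

2. Step 10. The bis(α-vinyl) aldehyde 15 may epimerise at C5, move its vinyl double bond into conjugation or lose the β-oxygen by elimination in the amine-containing enolate mixture before the aldol addition takes place. Fallback (sets out from 13, comes back at 28): the C1–C2 bonds are made from the alcohol oxidation level, so that no free aldehyde is handled. Diol 13 is coupled with 4-vinyl-1,3-dioxolan-2-one by transfer-hydrogenative anti-(hydroxymethyl)allylation ([Ir(cod)Cl]2, SEGPHOS with the enantiomer chosen for the C1 configuration, 4-cyano-3-nitrobenzoic acid, K3PO4, THF, 70 °C) to give the bis-homoallylic tetraol F8. Two-fold ring-closing metathesis as in step 11 gives the bis-cyclopentene tetraol F9, and hydrogenation as in step 12 gives the saturated tetraol F10. TEMPO and PhI(OAc)2 in MeCN–water oxidise only the two primary alcohols, giving the diacid F11. EDC·HCl, MeNH(OMe)·HCl and iPr2NEt then give 28.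

3. Step 5. The carbene complex may be intercepted by the primary hydroxyl of a second molecule or by the vinyl group, or the diol may slow the catalyst, so that ring closure to the oxan-3-one is incomplete. Fallback (sets out from 6, comes back at 8): the O–C6′ bond is made by SN2 etherification and not by carbene insertion. Lactone 6 is treated with chloromethyllithium (ICH2Cl, MeLi·LiBr, THF, −78 °C) to give the α-chloromethyl ketone F12. K2CO3 and NaI in acetone then let the C2′ hydroxyl displace the chloride in a 6-exo-tet closure, giving 8.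

Further compounds
F1 | step 6 | (5R,6S)-5-hydroxy-6-(hydroxymethyl)-1-[(4-methoxybenzyl)oxy]oct-7-en-2-one | OC[C@H](C=C)[C@H](O)CCC(=O)COCc1ccc(OC)cc1
F2 | step 6 | (5R,6S)-1-[(4-methoxybenzyl)oxy]-5-[(triethylsilyl)oxy]-6-{[(triethylsilyl)oxy]methyl}oct-7-en-2-one | CC[Si](CC)(CC)OC[C@H](C=C)[C@H](O[Si](CC)(CC)CC)CCC(=O)COCc1ccc(OC)cc1
F3 | step 6 | 1,4-bis(triphenyl-λ5-phosphanylidene)butane (bis-ylide) | c1ccccc1P(c1ccccc1)(c1ccccc1)=CCCC=P(c1ccccc1)(c1ccccc1)c1ccccc1
F4 | step 6 | open-chain (Z,Z)-diene, bis(4-methoxybenzyl) ether, tetrakis(triethylsilyl) ether | CC[Si](CC)(CC)OC[C@H](C=C)[C@H](O[Si](CC)(CC)CC)CC/C(COCc1ccc(OC)cc1)=C/CC/C=C(\COCc1ccc(OC)cc1)CC[C@@H](O[Si](CC)(CC)CC)[C@@H](C=C)CO[Si](CC)(CC)CC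
F5 | step 6 | open-chain (Z,Z)-bis-allylic alcohol, tetrakis(triethylsilyl) ether | CC[Si](CC)(CC)OC[C@H](C=C)[C@H](O[Si](CC)(CC)CC)CC/C(CO)=C/CC/C=C(\CO)CC[C@@H](O[Si](CC)(CC)CC)[C@@H](C=C)CO[Si](CC)(CC)CC
F6 | step 6 | open-chain (Z,Z)-bis-allylic chloride, tetrakis(triethylsilyl) ether | CC[Si](CC)(CC)OC[C@H](C=C)[C@H](O[Si](CC)(CC)CC)CC/C(CCl)=C/CC/C=C(\CCl)CC[C@@H](O[Si](CC)(CC)CC)[C@@H](C=C)CO[Si](CC)(CC)CC
F7 | step 6 | open-chain (Z,Z)-bis-allylic chloride tetraol | OC[C@H](C=C)[C@H](O)CC/C(CCl)=C/CC/C=C(\CCl)CC[C@@H](O)[C@@H](C=C)CO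
F8 | step 10 | bis-homoallylic tetraol (each end CH(OH)–CH(CH2OH)–CH=CH2 on C5) | OC[C@@H](C=C)[C@H](O)[C@H](C=C)[C@H]1CC/C(=C/CC/C=C2/CC[C@H]([C@@H](C=C)[C@@H](O)[C@H](C=C)CO)OC2)CO1
F9 | step 10 | bis-cyclopentene tetraol | OC[C@H]1C=C[C@H]([C@H]2CC/C(=C/CC/C=C3/CC[C@H]([C@H]4C=C[C@H](CO)[C@@H]4O)OC3)CO2)[C@H]1O
F10 | step 10 | bis-cyclopentane tetraol | OC[C@H]1CC[C@H]([C@H]2CC/C(=C/CC/C=C3/CC[C@H]([C@H]4CC[C@H](CO)[C@@H]4O)OC3)CO2)[C@H]1O
F11 | step 10 | bis(2-hydroxycyclopentanecarboxylic acid) | OC(=O)[C@H]1CC[C@H]([C@H]2CC/C(=C/CC/C=C3/CC[C@H]([C@H]4CC[C@H](C(=O)O)[C@@H]4O)OC3)CO2)[C@H]1O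
F12 | step 5 | (5R,6S)-1-chloro-5-hydroxy-6-(hydroxymethyl)oct-7-en-2-one | OC[C@H](C=C)[C@H](O)CCC(=O)CCl
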